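**Retrosynthetic overview**
1. All four benzene rings are bought. Fumaryl chloride 1 and two molecules of 1,3-bis(benzyloxy)benzene 2 give the (E)-enedione 3, which carries C3, C4 and both aroyl groups. Two molecules of 4-(benzyloxy)benzaldehyde 4 give the (E)-stilbene 5, which carries C2, C5 and both aryl groups.
2. Key disconnection: C2–C3 and C4–C5 of the oxolane are cut together. Stilbene 5 gives oxirane 6, which opens to the W-shaped carbonyl ylide 7, and 7 adds across the alkene of 3 to give oxolane 8.
3. Ring order: oxirane first, then oxolane, both closed in the same flask. The oxirane C–C bond is spent in making the dipole, and its oxygen becomes the ring oxygen.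
4. The ylide shape sets 2,5-cis and the alkene geometry sets 3,4-trans, so only one diastereomer is possible. The enantiomers of 8 are separated to give 9, and sixfold debenzylation gives 10.

Assumption: the elution order of the two enantiomers of 8 cannot be predicted. The fraction kept is the one whose ECD spectrum or crystal-structure analysis (anomalous dispersion) shows (2S,3R,4R,5R).

**Step 1**
Reactants: 1 fumaryl chloride; 2 1,3-bis(benzyloxy)benzene (2.1 equiv)
Product: 3 (E)-1,4-bis[2,4-bis(benzyloxy)phenyl]but-2-ene-1,4-dione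
Conditions: SnCl4 (2.2 equiv), CH2Cl2, −20 to 0 °C; cold aq. NaHCO3
Reagents that add atoms: none
Why: Twofold Friedel–Crafts acylation; position 4 of the resorcinol diether (para to one ether oxygen, ortho to the other) is the most activated open site, the E geometry of 1 is kept, SnCl4 at low temperature is mild enough for aryl benzyl ethers, and no stereocentre is formed.

**Step 2**
Reactants: 4 4-(benzyloxy)benzaldehyde (2 equiv)
Product: 5 (E)-1,2-bis[4-(benzyloxy)phenyl]ethene
Conditions: TiCl4, Zn dust, THF, 0 °C then reflux; recrystallisation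
Reagents that add atoms: none
Why: McMurry reductive coupling of an aromatic aldehyde gives mainly the E-stilbene, which crystallises pure; benzyl ethers survive and no stereocentre is formed.

**Step 3 (key step)**
Reactants: 5 (E)-1,2-bis[4-(benzyloxy)phenyl]ethene (1.5 equiv); 3 (E)-1,4-bis[2,4-bis(benzyloxy)phenyl]but-2-ene-1,4-dione
Product: 8 racemic {2,5-bis[4-(benzyloxy)phenyl]oxolane-3,4-diyl}bis{[2,4-bis(benzyloxy)phenyl]methanone} of relative configuration 2S,3R,4R,5R, via trans-oxirane 6 (not isolated), via carbonyl ylide 7 (not isolated)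
Conditions: dimethyldioxirane (acetone solution, 1.1 equiv per 5), CH2Cl2, 0 °C; volatiles off at 0 °C; then 3, 4-mesityl-2,6-di-p-tolylpyrylium tetrafluoroborate (5 mol%), solid K2CO3, CH2Cl2/MeCN, N2, 455 nm LEDs, 20 °C
Reagents that add atoms: dimethyldioxirane, CC1(C)OO1
Why: Proposed new method: syn oxygen transfer gives the acid-labile trans-oxirane 6 (hence not isolated); the excited pyrylium salt oxidises 6 by one electron, the C–C bond opens, and back electron transfer leaves the relaxed exo,exo (W-shaped) ylide 7; concerted suprafacial 1,3-dipolar cycloaddition of 7 to the very electron-poor E-alkene of 3 forms C2–C3 and C4–C5 at once, so the ylide shape fixes 2,5-cis and the alkene geometry fixes 3,4-trans, which allows only the 2,3-cis-3,4-trans-4,5-trans diastereomer (no endo/exo issue), obtained racemic because the alkene faces are enantiotopic; the closest known reaction type is the photoinduced-electron-transfer opening of 2,3-diaryloxiranes to carbonyl ylides and their [3+2] addition to fumarates and fumaronitrile.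

**Step 4**
Reactants: 8 racemic hexabenzyl oxolane diketone
Product: 9 {(2S,3R,4R,5R)-2,5-bis[4-(benzyloxy)phenyl]oxolane-3,4-diyl}bis{[2,4-bis(benzyloxy)phenyl]methanone}
Conditions: preparative SFC, immobilised amylose tris(3,5-dimethylphenylcarbamate) phase, CO2/2-propanol, 35 °C
Reagents that add atoms: none
Why: Chromatographic resolution of a racemate on a chiral stationary phase; no bond is changed, the neutral medium cannot enolise C3/C4, and this step fixes the absolute configuration of all four centres.

**Step 5**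
Reactants: 9 (2S,3R,4R,5R)-hexabenzyl oxolane diketone
Product: 10 [(2S,3R,4R,5R)-2,5-bis(4-hydroxyphenyl)oxolane-3,4-diyl]bis[(2,4-dihydroxyphenyl)methanone] (target)
Conditions: H2 (1 atm), Pd/C (10 wt%), EtOAc/THF, 20 °C, stopped at full conversion
Reagents that add atoms: none
Why: Catalytic hydrogenolysis of aryl benzyl ethers is faster than cleavage of the ring C–O bonds or reduction of the hydrogen-bonded aryl ketones, and the neutral medium avoids both enolisation at C3/C4 and quinone-methide opening at C2/C5, so no stereocentre is touched.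

**Compound list**
1 | fumaryl chloride | O=C(Cl)/C=C/C(=O)Cl | starting material
2 | 1,3-bis(benzyloxy)benzene | c1ccc(COc2cccc(OCc3ccccc3)c2)cc1 | starting material
3 | (E)-1,4-bis[2,4-bis(benzyloxy)phenyl]but-2-ene-1,4-dione | O=C(/C=C/C(=O)c1ccc(OCc2ccccc2)cc1OCc1ccccc1)c1ccc(OCc2ccccc2)cc1OCc1ccccc1 | intermediate
4 | 4-(benzyloxy)benzaldehyde | O=Cc1ccc(OCc2ccccc2)cc1 | starting material
5 | (E)-1,2-bis[4-(benzyloxy)phenyl]ethene | C(Oc1ccc(/C=C/c2ccc(OCc3ccccc3)cc2)cc1)c1ccccc1 | intermediate
6 | trans-2,3-bis[4-(benzyloxy)phenyl]oxirane (racemic, 2R,3R drawn) | C(Oc1ccc([C@H]2O[C@@H]2c2ccc(OCc3ccccc3)cc2)cc1)c1ccccc1 | intermediate (not isolated)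
7 | exo,exo carbonyl ylide of bis[4-(benzyloxy)benzylidene] oxide | C(Oc1ccc(/C=[O+]/[CH-]c2ccc(OCc3ccccc3)cc2)cc1)c1ccccc1 | intermediate (not isolated)
8 | racemic hexabenzyl oxolane diketone (relative configuration as drawn) | O=C(c1ccc(OCc2ccccc2)cc1OCc1ccccc1)[C@@H]1[C@@H](C(=O)c2ccc(OCc3ccccc3)cc2OCc2ccccc2)[C@H](c2ccc(OCc3ccccc3)cc2)O[C@@H]1c1ccc(OCc2ccccc2)cc1 | intermediate
9 | (2S,3R,4R,5R)-hexabenzyl oxolane diketone, single enantiomer | O=C(c1ccc(OCc2ccccc2)cc1OCc1ccccc1)[C@@H]1[C@@H](C(=O)c2ccc(OCc3ccccc3)cc2OCc2ccccc2)[C@H](c2ccc(OCc3ccccc3)cc2)O[C@@H]1c1ccc(OCc2ccccc2)cc1 | intermediate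
10 | [(2S,3R,4R,5R)-2,5-bis(4-hydroxyphenyl)oxolane-3,4-diyl]bis[(2,4-dihydroxyphenyl)methanone] | O=C(c1ccc(O)cc1O)[C@@H]1[C@@H](C(=O)c2ccc(O)cc2O)[C@H](c2ccc(O)cc2)O[C@@H]1c1ccc(O)cc1 | target

**Total step count:** 5. **Longest linear sequence:** 4 (4 → 5 → 8 → 9 → 10; the branch 1 + 2 → 3 is one step).

**The three steps most likely to fail**

Step 3. Oxirane 6 may rearrange to the diarylacetaldehyde before it is oxidised. Enedione 3 may isomerise to the Z form under the light, which would give 3,4-cis adducts, or it may quench the photocatalyst.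

The fallback sets out from 3 and 4 and comes back at 8, and it is ionic instead of photochemical. Conjugate reduction of 3 (Na2S2O4, aqueous THF) gives 1,4-bis[2,4-bis(benzyloxy)phenyl]butane-1,4-dione F4. Double soft enolisation (Me3SiOTf, Et3N, CH2Cl2, 0 °C) then gives (1Z,3Z)-1,4-bis[2,4-bis(benzyloxy)phenyl]-1,4-bis(trimethylsilyloxy)buta-1,3-diene F5.

F5 takes up two equivalents of 4 under catalytic Me3SiOTf at −78 °C. The sequence is a Mukaiyama aldol addition, oxocarbenium formation from the silyl ether and the second aldehyde, and closure by the remaining enol silane. Such enol-to-oxocarbenium closures normally give 2,5-cis rings, but 3,4-trans is less secure here, so other diastereomers would have to be removed before step 4.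

Step 1. SnCl4 may strip the benzyl ether ortho to the new ketone, and the free phenol then adds to the enedione. The activated arene may also add to 3 in a conjugate sense.

The fallback sets out from 1 and 2 and comes back at 3, with the polarity reversed (aryl nucleophile, acyl electrophile).
- Compound 1 with N,O-dimethylhydroxylamine hydrochloride and pyridine gives (E)-N,N'-dimethoxy-N,N'-dimethylbut-2-enediamide F1.
- Compound 2 with N-bromosuccinimide in MeCN gives 1-bromo-2,4-bis(benzyloxy)benzene F2.
- Bromine–lithium exchange on F2 (n-BuLi, THF, −78 °C) gives [2,4-bis(benzyloxy)phenyl]lithium F3.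
- Two equivalents of F3 add to F1, and the chelated adducts collapse to 3 on NH4Cl quench.

Step 5. The ring C–O bonds are doubly benzylic and become more labile once the para phenols are free. The ketones may also be over-reduced.

The fallback sets out from 9 and comes back at 10, in two stages. Chelation-controlled Lewis-acid cleavage of only the two ether groups ortho to the ketones (MgBr2·OEt2, toluene/Et2O, 60 °C) gives {(2S,3R,4R,5R)-2,5-bis[4-(benzyloxy)phenyl]oxolane-3,4-diyl}bis{[4-(benzyloxy)-2-hydroxyphenyl]methanone} F6. The ketones in F6 are deactivated by hydrogen bonding. The remaining four benzyl groups are then removed by transfer hydrogenolysis (1,4-cyclohexadiene, Pd/C, EtOH/THF), which keeps the hydrogen supply low and spares the ring.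

**Further compounds**
F1 | step 1 | (E)-N,N'-dimethoxy-N,N'-dimethylbut-2-enediamide | CON(C)C(=O)/C=C/C(=O)N(C)OC
F2 | step 1 | 1-bromo-2,4-bis(benzyloxy)benzene | Brc1ccc(OCc2ccccc2)cc1OCc1ccccc1
F3 | step 1 | [2,4-bis(benzyloxy)phenyl]lithium | [Li]c1ccc(OCc2ccccc2)cc1OCc1ccccc1
F4 | step 3 | 1,4-bis[2,4-bis(benzyloxy)phenyl]butane-1,4-dione | O=C(CCC(=O)c1ccc(OCc2ccccc2)cc1OCc1ccccc1)c1ccc(OCc2ccccc2)cc1OCc1ccccc1
F5 | step 3 | (1Z,3Z)-1,4-bis[2,4-bis(benzyloxy)phenyl]-1,4-bis(trimethylsilyloxy)buta-1,3-diene | C[Si](C)(C)O/C(=C\C=C(/O[Si](C)(C)C)c1ccc(OCc2ccccc2)cc1OCc1ccccc1)c1ccc(OCc2ccccc2)cc1OCc1ccccc1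
F6 | step 5 | {(2S,3R,4R,5R)-2,5-bis[4-(benzyloxy)phenyl]oxolane-3,4-diyl}bis{[4-(benzyloxy)-2-hydroxyphenyl]methanone} | O=C(c1ccc(OCc2ccccc2)cc1O)[C@@H]1[C@@H](C(=O)c2ccc(OCc3ccccc3)cc2O)[C@H](c2ccc(OCc3ccccc3)cc2)O[C@@H]1c1ccc(OCc2ccccc2)cc1
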